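**The vessel.** A closed, stirred vessel at constant temperature holds starting material and reagent, and earlier runs show how such charges behave.

| flask | starting material | reagent | remark | time |
|---|---|---|---|---|
| epsilon | 1.5 M | 0.68 M | run made earlier |  |
| delta | 1.5 M | 1 M | run made earlier |  |
| eta | 0.75 M | 1.35 M | run made earlier |  |
| flask | 1.5 M | 1.35 M |  | 20 min |

- epsilon (time / min: side product / %, target / %): 1.33: 17, 0; 2.50: 25, 0; 5.00: 48, 2; 8.00: 61, 0; 15.0: 84, 1
- delta (time / min: side product / %, target / %): 3.00: 24, 0; 6.00: 53, 0; 10.0: 74, 0; 12.0: 74, 0; 15.0: 79, 1
- eta (time / min: side product / %, target / %): 1.33: 16, 0; 4.00: 38, 2; 8.00: 61, 1; 12.0: 75, 1; 15.0: 83, 1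

(each reading ± 2 percentage points)

* amount of side product in percent of the starting material charged, at 4.0 min, 10 min and 20 min

**First instants.** In the epsilon run, side product is there by the first reading, 17% at 1.33 min, while target stays within about one scatter of 2 percentage points. By 15.0 min that run has made 1.26 M of side product, more than its 0.68 M of reagent, so side product does not take reagent one to one.

**Frozen reagent.** As a trial I leave reagent out of my reckoning and count lost starting material as side product. The two runs at 1.5 M average 81.5% at 15.0 min, which gives a loss constant of 0.112 min⁻¹. From it I carry one number, the halving time (half-life), 6.16 min: the time in which starting material falls to half of whatever is present.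

**Second flask.** The eta run has half the starting material and twice the reagent of the epsilon run, and it played no part in that number. At 12.0 min the halving time predicts 73.9% for it, and the reading is 75%.

**Middle, end.** For the new flask I reckon 36.1% at 4.0 min and 67.4% at 10 min. At 20 min, 3.25 halving times have passed, which gives 89.5%. That last figure lies beyond the readings, which stop at 15.0 min.

**The forecast.** It gives 38%, 70% and 91%, on the ground “So the side product forms by a simple first-order loss of starting material, independent of reagent.” At 20 min it stands 1.5 points above mine.

**The result.** The flask gives 37.8%, 68.8% and 88.7%, within the forecast's margin.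

    starting material → side product (k = 0.120 min⁻¹)
    starting material + reagent → intermediate A (k = 0.00300 M⁻¹ min⁻¹)
    intermediate A → intermediate B (k = 0.120 min⁻¹)
    reagent + intermediate B → intermediate C (k = 0.0420 M⁻¹ min⁻¹)
    reagent + intermediate A ⇌ intermediate D (K = 0.430 M⁻¹, k = 0.00390 M⁻¹ min⁻¹)
    intermediate C → target (k = 0.500 min⁻¹)

**Two paths.** In the flask, the path from starting material and reagent to intermediate A would by itself halve the starting material in 170 min, with reagent as charged, which is 27.6 times my halving time of 6.16 min. At 20.0 min the direct path to side product still uses starting material 31 times as fast as that path, and the flask holds 88.7% side product, 8.38% starting material and 95.7% of its reagent charge.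

(The earlier runs and the new flask were generated by integration for an exercise; scatter was added.)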